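The numbers in the tables stem from a simulated flask with made-up constants, noise included.

A one-step world has one clock: substrate turns into target, and target stays. In these runs target rose and then fell, so I reckoned with two clocks.

| flask | substrate | partner | remark | time |
|---|---|---|---|---|
| north-east | 0.28 M (fed, over 40 min) | 0.80 M | run made earlier |  |
| west | 0.44 M (fed, over 40 min) | 0.80 M | run made earlier |  |
| south-west | 0.20 M (fed, over 40 min) | 1.6 M | run made earlier |  |
| flask | 0.20 M (fed, over 40 min) | 0.800 M |  | 20 h |

- north-east (time / h: target / %, substrate / %): 2.00: 10.5, 68.4; 3.00: 15.0, 55.8; 5.00: 18.9, 37.8; 8.00: 19.6, 22.8; 15.0: 17.0, 7.2; 25.0: 13.2, 1.5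
- west (time / h: target / %, substrate / %): 2.00: 11.7, 69.9; 3.00: 14.5, 57.7; 5.00: 18.9, 41.0; 8.00: 19.8, 26.1; 15.0: 16.3, 11.1; 25.0: 13.0, 2.5
- south-west (time / h: target / %, substrate / %): 2.00: 18.9, 47.3; 4.00: 25.5, 19.8; 6.00: 26.4, 8.8; 12.0: 18.7, 0.7; 25.0: 10.9, 0

(readings scatter by 0.5 percentage points)

- the numbers in the tables scatter with a standard deviation of 0.5 percentage points

1. time up to 20 h at which target stands highest
2. the amount of target, in percent of the substrate charged, at that time
3. the first time at which target reaches 10 %, in the same percent

I counted turnovers on each clock. In the south-west run, with more partner than the others, the first two substrate readings gave a rate constant of 0.272 M⁻¹ h⁻¹, with [partner] taken as charged. I assumed one partner per substrate and took [partner] at mid-course. The flask's substrate clock, a pseudo-first-order constant, was then 0.190 h⁻¹.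

At the first south-west reading, target was 35.9 % of the substrate lost, so I used that share. At the north-east top, inflow and loss of target balance. That reading gave a target clock of 0.0749 h⁻¹.

The number I carried was the turnover ratio, substrate turnovers per target turnover, 2.54 in the flask.

The curve starts at a slope of share times substrate clock, and its knee comes as substrate thins. At the top, target over substrate equals share times ratio, 0.912, so I expected target there still less than substrate, and the two lines to cross soon after. Beyond that I could read no level: the south-west run still showed 10.9 % at 25.0 h.

| Landmark | Time | Target |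
|---|---|---|
| Asked level (loss of target ignored) | 1.72 h | 10.0 % |
| Top | 8.07 h | 19.6 % |

The forecast gave 20.2 % at 6.8 h and the asked level at 1.8 h, saying “The flask should closely follow the north-east run”, and its top came earlier than mine.

The flask gave 20.9 % at 7.49 h, and the asked level at 1.71 h.

    substrate + partner → target (k = 0.118 M⁻¹ h⁻¹)
    substrate + partner → isomer of the product A (k = 0.103 M⁻¹ h⁻¹)
    substrate + partner → second isomer (k = 0.0779 M⁻¹ h⁻¹)
    target ⇌ isomer of the product B (K = 3.10, k = 0.0957 h⁻¹)

While substrate and partner stood together, parallel steps made target, isomer of the product A and second isomer, which held 20.9 %, 26.8 % and 20.2 % at 7.49 h. Target meanwhile exchanged with isomer of the product B, with a relaxation half-life of 5.48 h, shorter than 20 h. At that time the flask's own target and substrate, put into the top balance, gave a ratio of 2.61, against the 2.54 I had carried.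

With 2.0 M of partner, I scaled the ratio 2.54 by mid-course [partner] to 6.90, and my top rose to 25.9 %. That neighbour flask, computed, reached 27.7 %.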